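The lactam ring is cut at C2–C3 and C4–C5, leaving a C5–N1–C2(=O) aminomethyl–carbamoyl unit that already carries the benzyl group, and the unsubstituted C3–C4 ethano bridge. The key step joins them in one flask: an open-chain N-(methoxycarbonyl)-N-benzylglycine loses CO2 under photoredox catalysis, the α-amino radical adds to tert-butyl acrylate (C4–C5), and the ester enolate so formed acylates itself on the carbamate carbonyl (C2–C3). It exploits that C5 is α to N1, C2 is an acyl carbon and C3 is α to the lactam carbonyl, where a traceless ester can sit. Ester and methyl ethers are then removed and the catechol ring is brominated at all three free positions.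

Key step: step 3

Remark: the target has no stereocentre; compounds 7 and 8 are racemic at C3 of the lactam ring, and this centre becomes a CH2 group in step 4.

Step 1
Reactants: 1 3,4-dimethoxybenzaldehyde; 2 glycine
Product: 3 N-(3,4-dimethoxybenzyl)glycine
Conditions: NaOH, MeOH, rt; NaBH4, 0 °C; HCl to pH 6
Reagents that add atoms: none
Why: Reductive amination, in which the imine of sodium glycinate is formed before NaBH4 is added so that dialkylation is limited, and the zwitterionic secondary amine should precipitate at its isoelectric point.

Step 2
Reactants: 3 N-(3,4-dimethoxybenzyl)glycine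
Product: 4 N-(methoxycarbonyl)-N-(3,4-dimethoxybenzyl)glycine
Conditions: ClCO2Me, 1 M NaOH, THF, 0 °C; HCl to pH 2
Reagents that add atoms: methyl chloroformate, COC(=O)Cl
Why: Schotten–Baumann N-acylation, in which the secondary amine outcompetes the carboxylate for the chloroformate and any mixed anhydride is hydrolysed back in the aqueous base, so that only the methyl carbamate should remain.

Step 3
Reactants: 4 N-(methoxycarbonyl)-N-(3,4-dimethoxybenzyl)glycine; 5 tert-butyl acrylate
Product: 7 tert-butyl 1-(3,4-dimethoxybenzyl)-2-oxopyrrolidine-3-carboxylate (racemic), via open-chain Giese adduct 6 (not isolated)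
Conditions: KOtBu (1 equiv), 4CzIPN (2 mol %), DMF, blue LEDs, rt, N2 stream; then KOtBu (2.5 equiv), THF, 0 °C to rt, same flask; 1 M HCl
Reagents that add atoms: none
Why: The excited organic photocatalyst oxidises the potassium carboxylate of 4, loss of CO2 gives the carbamate-substituted aminomethyl radical at the future C5, and this nucleophilic radical adds to the β-carbon of the acrylate (Giese addition) to make the C4–C5 bond, after which the electrophilic α-ester radical is reduced by the reduced photocatalyst to the ester enolate (radical–polar crossover). That enolate, or the enolate regenerated from protonated adduct 6 by the KOtBu added to the same flask, attacks the carbamate carbonyl and expels methoxide to make the C2–C3 bond (Dieckmann-type Claisen condensation). The closest known reaction types are the photoredox decarboxylative conjugate addition of N-carbamoyl amino acids to acrylates and the intramolecular acylation of carbanions by carbamates with loss of alkoxide. The lactam ring closes in the 5-exo-trig mode at the carbamate carbonyl. The new stereocentre at C3 forms without control as a racemate and needs none, because step 4 turns it into a CH2 group. The step needs the radical to arise only at the glycine carbon and not at the benzylic CH2, which the position of the carboxyl group secures, and it needs acylation at the carbamate in preference to intermolecular Claisen condensation, which the five-membered transition state, the hindered tert-butyl ester and the irreversible deprotonation of the β-amido ester product should secure.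

Step 4
Reactants: 7 tert-butyl 1-(3,4-dimethoxybenzyl)-2-oxopyrrolidine-3-carboxylate
Product: 9 1-(3,4-dihydroxybenzyl)pyrrolidin-2-one, via catechol acid 8 (not isolated)
Conditions: BBr3, CH2Cl2, −78 °C to rt; H2O, 0 °C; then AcOH, 110 °C
Reagents that add atoms: none
Why: Lewis-acid dealkylation by BBr3 should cleave both aryl methyl ethers and the tert-butyl ester while the lactam stays intact, and the resulting 2-oxopyrrolidine-3-carboxylic acid is a malonic half-amide that loses CO2 on heating (thermal decarboxylation), which erases the C3 stereocentre.

Step 5
Reactants: 9 1-(3,4-dihydroxybenzyl)pyrrolidin-2-one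
Product: 10 1-(2,3,6-tribromo-4,5-dihydroxybenzyl)pyrrolidin-2-one
Conditions: Br2 (3.1 equiv), AcOH, rt
Reagents that add atoms: bromine, BrBr
Why: Electrophilic aromatic bromination, in which each of the three free positions of the arene ring is ortho or para to a hydroxyl group, so that three equivalents of Br2 should fill all of them without any regiochemical choice while the lactam is inert.

Compound list
1 | 3,4-dimethoxybenzaldehyde | COc1ccc(C=O)cc1OC | starting material
2 | glycine | NCC(=O)O | starting material
3 | N-(3,4-dimethoxybenzyl)glycine | COc1ccc(CNCC(=O)O)cc1OC | intermediate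
4 | N-(methoxycarbonyl)-N-(3,4-dimethoxybenzyl)glycine | COC(=O)N(CC(=O)O)Cc1ccc(OC)c(OC)c1 | intermediate
5 | tert-butyl acrylate | C=CC(=O)OC(C)(C)C | starting material
6 | tert-butyl 4-[(methoxycarbonyl)(3,4-dimethoxybenzyl)amino]butanoate (formed in the flask, not isolated) | COC(=O)N(CCCC(=O)OC(C)(C)C)Cc1ccc(OC)c(OC)c1 | intermediate
7 | tert-butyl 1-(3,4-dimethoxybenzyl)-2-oxopyrrolidine-3-carboxylate, racemic at C3 | CC(C)(C)OC(=O)C1CCN(Cc2ccc(OC)c(OC)c2)C1=O | intermediate
8 | 1-(3,4-dihydroxybenzyl)-2-oxopyrrolidine-3-carboxylic acid, racemic at C3 (formed in the flask, not isolated) | OC(=O)C1CCN(Cc2ccc(O)c(O)c2)C1=O | intermediate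
9 | 1-(3,4-dihydroxybenzyl)pyrrolidin-2-one | O=C1CCCN1Cc1ccc(O)c(O)c1 | intermediate
10 | 1-(2,3,6-tribromo-4,5-dihydroxybenzyl)pyrrolidin-2-one | O=C1CCCN1Cc1c(Br)c(O)c(O)c(Br)c1Br | target

Total step count: 5
Longest linear sequence: 5 steps (1 and 2 to 3, 4, 7, 9, 10)

Steps most likely to fail

Step 3. Protonation of the ester enolate may outrun acylation, and the dialkyl carbamate may prove too poor an acceptor. Ring closure would then stall at the open-chain stage or give way to intermolecular Claisen condensation and alkoxide exchange at the carbamate. The fallback sets out from 1 and builds the lactam by N-acylation instead. Reductive amination of 1 with methyl 4-aminobutanoate hydrochloride (NaBH(OAc)3, Et3N, 1,2-dichloroethane, rt) should give methyl 4-[(3,4-dimethoxybenzyl)amino]butanoate F1. Heating F1 in toluene should close it, with loss of methanol, to 1-(3,4-dimethoxybenzyl)pyrrolidin-2-one F2. BBr3 in CH2Cl2 should then cleave both methyl ethers, and the fallback comes back to the route at 9.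

Step 5. The electron-rich catechol may be over-oxidised to the ortho-quinone by Br2, or attacked at the ring carbon that bears the CH2 group (para to a hydroxyl) with loss of the lactam-bearing unit. The fallback sets out from 7 and brominates before the phenols are set free. Acidolysis of the tert-butyl ester (CF3CO2H, CH2Cl2, rt) should give 1-(3,4-dimethoxybenzyl)-2-oxopyrrolidine-3-carboxylic acid F3, and heating in toluene should decarboxylate it to 1-(3,4-dimethoxybenzyl)pyrrolidin-2-one F2. Exhaustive bromination (excess Br2, FeBr3, CH2Cl2, dark) should give 1-(2,3,6-tribromo-4,5-dimethoxybenzyl)pyrrolidin-2-one F4. BBr3 in CH2Cl2 should then remove both methyl groups, and the fallback comes back to the route at 10.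

Step 4. The unprotected catechol may oxidise and oligomerise during the hot decarboxylation, or loss of CO2 from the polar catechol acid may stay incomplete. The fallback sets out from 7 and decarboxylates while the phenols are still protected. CF3CO2H in CH2Cl2 should give 1-(3,4-dimethoxybenzyl)-2-oxopyrrolidine-3-carboxylic acid F3, and refluxing toluene should convert it into 1-(3,4-dimethoxybenzyl)pyrrolidin-2-one F2. BBr3 in CH2Cl2 at −78 °C to rt should then cleave the two methyl ethers, and the fallback comes back to the route at 9.

Further compounds
F1 | step 3 | methyl 4-[(3,4-dimethoxybenzyl)amino]butanoate | COC(=O)CCCNCc1ccc(OC)c(OC)c1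
F2 | step 3 | 1-(3,4-dimethoxybenzyl)pyrrolidin-2-one | COc1ccc(CN2CCCC2=O)cc1OC
F3 | step 4 | 1-(3,4-dimethoxybenzyl)-2-oxopyrrolidine-3-carboxylic acid, racemic at C3 | COc1ccc(CN2CCC(C(=O)O)C2=O)cc1OC
F4 | step 5 | 1-(2,3,6-tribromo-4,5-dimethoxybenzyl)pyrrolidin-2-one | COc1c(Br)c(Br)c(CN2CCCC2=O)c(Br)c1OC
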